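All runs stem from a simulated flask with made-up constants, noise included.

Substrate and reagent stand at the same charges in the south-west, north-west, red and amber flasks, so their ratio stays at 95.0%, and what changes is free catalyst and time.

| flask | substrate | reagent | free catalyst | remark | time |
|---|---|---|---|---|---|
| south-west | 0.40 M | 0.38 M | 0.56 mM | run made earlier |  |
| north-west | 0.40 M | 0.38 M | 0.88 mM | run made earlier |  |
| red | 0.40 M | 0.380 M | 0.40 mM |  | 20 h |
| amber | 0.40 M | 0.380 M | 0.40 mM |  | 12 h |

| run | time / h | target / % |
|---|---|---|
| south-west | 4.00 | 51.5 |
| south-west | 8.00 | 77.7 |
| south-west | 12.0 | 89.2 |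
| south-west | 15.0 | 92.0 |
| south-west | 20.0 | 92.1 |
| south-west | 25.0 | 91.4 |
| north-west | 4.00 | 70.2 |
| north-west | 8.00 | 89.6 |
| north-west | 12.0 | 93.2 |
| north-west | 15.0 | 92.8 |
| north-west | 20.0 | 93.2 |
| north-west | 25.0 | 90.5 |

(standard deviation of a reading: 0.5 percentage points)

- the analysis behind the earlier runs scatters by 0.5 percentage points, standard deviation

1. which of the two ends with the higher amount of target, in percent of the substrate charged ("neither" if they lie within 2 percentage points) (red / amber / neither)
2. target at the end, in percent of the substrate charged, red
3. target at the end, in percent of the substrate charged, amber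

Two chemists dispute this. The ceiling chemist looks at the ends. Reagent is the limiting reagent by charge, and at 20.0 h the earlier runs read just below 95.0%, at 92.1% and 93.2%. At 12 h they already read 89.2% and 93.2%, so she expects red and amber to end near that ceiling, within 2 percentage points of each other: neither.

The dose chemist looks at the early slope. She takes the natural logarithm of one over the fraction not yet turned into target and divides it by catalyst times time. The first readings give 0.323 /mM/h for south-west and 0.344 /mM/h for north-west, so she uses their mean, 0.333 /mM/h. In powers of ten, the catalyst decade, the catalyst-time that cuts the unconverted fraction tenfold, is 6.90 mM·h.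

Red gets 8.00 mM·h, which is 1.16 decades, and amber gets 4.80 mM·h, which is 0.695 decades. Her reckoning therefore gives 93.1% target for red and 79.8% for amber.

The forecast takes her side: red ends higher, with red at 91.5% (89.5% to 93%) and amber at 79.5% (76.5% to 82%). Its ground is “Catalyst × time is then the useful scale.” Its value for red is not her reckoning: the forecast has red reaching the plateau.

The simulation gives red 90.6% and amber 80.7%, so red ends higher, by 9.9 points against a margin of 2 points.

    reagent + free catalyst ⇌ catalyst intermediate A (K = 3.74 /M, k = 75.6 /M/min)
    catalyst intermediate A → catalyst intermediate B (k = 3.82 /min)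
    substrate + catalyst intermediate B → catalyst intermediate C (k = 46.4 /M/min)
    catalyst intermediate C → free catalyst + target (k = 267 /min)
    target → over-reaction product (k = 3.22 × 10⁻⁵ /min)

Amber falls short of red through its shorter time. The amber flask run to 20 h has red's 1.16 decades instead of 0.695, and its target rises from 80.7% to 90.6%, a gain of 9.9 points. The ceiling view is right further along the earlier runs: south-west at 15.0 h, with 1.22 decades, reads 92.0%, and north-west at 12.0 h, with 1.53 decades, reads 93.2%. Amber stops at 0.695 decades, with 18.2% of its substrate still left.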